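Of the free catalyst charged to this flask, 84.1 % is expected to work: 0.51 mM less the 81 µM of impurity, if each impurity takes one catalyst out of the round. This fraction is called here the working share.

all flasks: impurity 81 µM

|  | starting material | second substrate | free catalyst | remark |
|---|---|---|---|---|
| elm | 0.20 M | 0.60 M | 0.51 mM | run made earlier |
| cedar | 0.45 M | 0.60 M | 0.51 mM | run made earlier |
| maple | 0.30 M | 0.60 M | 0.77 mM | run made earlier |
| flask | 0.30 M | 0.600 M | 0.51 mM |  |

- elm (time / h: target / %): 1.33: 6.1; 2.50: 9.9; 4.00: 14.8; 5.00: 17.4
- cedar (time / h: target / %): 0.667: 2.4; 1.50: 5.8; 3.00: 9.7; 5.00: 17.5
- maple (time / h: target / %): 0.417: 4.6; 0.833: 4.2; 2.00: 12.5; 5.00: 27.6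

(each reading ± 1 percentage point)

1. apparent order in second substrate when 20 % of the starting material are converted (percent change of the rate of making target for one percent more second substrate charged)
2. apparent order in free catalyst when 20 % of the starting material are converted (percent change of the rate of making target for one percent more free catalyst charged)

- no earlier run changes the charge of second substrate; that part of a forecast is a guess

Start with the main step alone: starting material meets catalyst and leaves as target. The last readings of elm and cedar, at 5.00 h, give first-order rate constants of 0.0382 h⁻¹ and 0.0385 h⁻¹, although cedar holds 2.25 times the starting material of elm. So a molecule of starting material has about the same chance per hour in both runs, which is pseudo-first-order behaviour. In this picture the order in catalyst is one. Maple differs from elm in starting material as well as in catalyst, so the comparison is made on this rate constant, and maple's should be 1.51 times elm's.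

Now add the impurity. The working catalyst becomes [free catalyst] − [impurity], so one percent more charge is 1/w percent more working catalyst, and the order rises to 1.19. Maple's rate constant should then be 1.61 times elm's. The last readings give 1.69, nearer to this value than to the first, but with a scatter of 1 percentage point on each reading the check is weak.

Last comes the second substrate. Elm, cedar and maple hold 0.60 M, 0.60 M and 0.60 M, so these readings show no slope in it, and this reckoning commits to no value, not even a sign. For catalyst the reckoning stays at 1.19.

The forecast gives 1.2 for free catalyst, in line with this reckoning, and 0.8 for second substrate, on the grounds that “Its order is a prior guess”.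

The simulation gives 1.2 in free catalyst and −0.66 in second substrate.

    starting material + free catalyst ⇌ catalyst intermediate A (K = 7.29 M⁻¹, k = 894 M⁻¹ h⁻¹)
    catalyst intermediate A → free catalyst + target (k = 176 h⁻¹)
    second substrate + free catalyst ⇌ catalyst intermediate B (K = 125 M⁻¹, k = 484 M⁻¹ h⁻¹)
    catalyst intermediate B → free catalyst + second product (k = 66.4 h⁻¹)
    free catalyst + impurity → spent catalyst (k = 83600 M⁻¹ h⁻¹)

The order in second substrate is negative, where the forecast had 0.8. In this flask, catalyst intermediate B holds 56.4 % of the catalyst charged at 4.00 h and 54.9 % at 8.00 h, on either side of the 5.45 h at which 20 % of the starting material are converted. Divided by the working share of 84.1 %, these are fractions 0.671 and 0.653 of the working catalyst, against an order of −0.66.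

The runs stem from a simulated flask from invented constants, and the scatter is random.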